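The cyclopentenone ring is divided into a two-carbon and a three-carbon piece. Ring C-3 and C-4, with the acetoxy group and the complete (Z)-octenyl chain, are the carbonyl and α-carbon of (Z)-dec-4-enal; C-5, C-1 and C-2, with the chlorine, are 1,3-dichloroacetone. In the key step the chiral enamine of the α-acetoxy aldehyde is C-alkylated by dichloroacetone, which makes the C-4–C-5 bond and the quaternary stereocentre, and the iminium formed closes by a Mannich reaction and loses the amine, which makes the C-2=C-3 bond: a (3+2) annulation that exploits the 1,4-relation between the ring carbonyl C-1 and the aldehyde carbon C-3 across C-4. Aldol condensation at C-5 completes the dienone.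

Key step: step 3

Remark: ring positions are numbered as in cyclopent-2-en-1-one (C-1 carbonyl, C-2 bearing chlorine, C-3 CH, C-4 quaternary acetoxy carbon, C-5); the descriptor of C-4 is S in the annulation product and in the aldol intermediates and R in the target only because C-5 outranks C-3 once it carries the exocyclic double bond, the spatial arrangement being the same.

Step 1
Reactants: 1 (4Z)-dec-4-enal
Product: 2 rac-(4Z)-2-acetoxydec-4-enal
Conditions: MeNH(OAc)·HCl, DMSO, rt
Reagents that add atoms: N-methyl-O-acetylhydroxylamine hydrochloride, CNOC(C)=O.Cl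
Why: α-Acyloxylation of an aldehyde with an N-alkyl-O-acylhydroxylamine, in which condensation at the carbonyl group is followed by a [3,3]-sigmatropic shift of the acetoxy group from nitrogen to the α-carbon and hydrolysis, should leave the skipped (Z)-alkene alone; the new stereocentre forms racemic and is erased again in step 2.

Step 2
Reactants: 2 rac-(4Z)-2-acetoxydec-4-enal; 3 (2S,5S)-2,5-dimethylpyrrolidine
Product: 4 (1Z,4Z)-1-[(2S,5S)-2,5-dimethylpyrrolidin-1-yl]deca-1,4-dien-2-yl acetate
Conditions: 4 Å molecular sieves, CH2Cl2, 0 °C to rt; used crude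
Reagents that add atoms: none
Why: Enamine condensation of the α-branched aldehyde with the secondary amine, driven by removal of water, should place the small acetoxy oxygen and not the allylic CH2 group syn to the hindered nitrogen (1,3-allylic strain and the cis preference of 1,2-diheteroatom alkenes), which removes the racemic α-stereocentre and gives the (1Z)-enamine.

Step 3
Reactants: 4 (1Z,4Z)-1-[(2S,5S)-2,5-dimethylpyrrolidin-1-yl]deca-1,4-dien-2-yl acetate; 5 1,3-dichloroacetone
Product: 8 (4S)-4-acetoxy-2-chloro-4-[(2Z)-oct-2-en-1-yl]cyclopent-2-en-1-one, via iminium chloride 6 (not isolated), via Mannich base hydrochloride 7 (not isolated)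
Conditions: 5 (3 equiv), MeCN, 0 to 45 °C; then AcOH, 45 °C
Reagents that add atoms: none
Why: The nucleophilic enamine carbon (future ring C-4) displaces one chloride of 5 in an SN2 C-alkylation and gives iminium salt 6, which has no α-hydrogen and so cannot revert to an enamine; the chloromethyl ketone then enolises toward its CHCl carbon, which adds to the iminium carbon (intramolecular Mannich reaction) to give 7, and E1cB loss of the protonated amine leaves the conjugated 2-chloro enone 8. The closest known reaction types are the Stork enamine alkylation with α-halo ketones followed by cyclodehydration of the 1,4-dicarbonyl unit and the (3+2) cyclopentenone annulation of enamines with α,α'-dihalo ketones, which make the same two ring bonds. The five-membered ring is closed in the Mannich step, a 5-(enolendo)-exo-trig addition of the enol to the iminium carbon, the mode of closure by which 1,4-dicarbonyl compounds give cyclopentenones. The single stereocentre, C-4, is set in the alkylation: in the (1Z)-enamine the methyl group of the C2-symmetric (2S,5S)-pyrrolidine that lies beside the double bond covers one face, so that 5 should add to the other face and give the (4S)-acetate, which is the (R)-centre of the target. The step needs C- instead of N-alkylation and a single alkylation, which the hindered nitrogen and the excess of 5 should secure, and enolisation toward CHCl instead of toward C-5 (where loss of acetate would follow), which the higher acidity of the chloromethyl group and the acidic, base-free medium favour. The enantiomeric purity rests on the enamine geometry, in which the small acetoxy oxygen and not the CH2 group sits syn to the hindered nitrogen.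

Step 4
Reactants: 9 hex-5-ynoic acid
Product: 10 7-hydroxyhept-5-ynoic acid
Conditions: n-BuLi (2.1 equiv), THF, −78 to 0 °C; (CH2O)n; aq. HCl
Reagents that add atoms: paraformaldehyde (as formaldehyde), C=O
Why: Double deprotonation gives the carboxylate–acetylide, whose acetylide carbon adds to formaldehyde (hydroxymethylation of a terminal alkyne); no stereocentre is formed.

Step 5
Reactants: 10 7-hydroxyhept-5-ynoic acid
Product: 11 methyl 7-hydroxyhept-5-ynoate
Conditions: MeOH, H2SO4 (cat.), 40 °C
Reagents that add atoms: methanol, CO
Why: Fischer esterification of the carboxylic acid in methanol, under which the propargylic alcohol is inert.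

Step 6
Reactants: 11 methyl 7-hydroxyhept-5-ynoate
Product: 12 methyl (5Z)-7-hydroxyhept-5-enoate
Conditions: H2 (1 atm), Pd/CaCO3 poisoned with Pb(OAc)2, quinoline, EtOAc, rt
Reagents that add atoms: none
Why: Syn addition of one equivalent of hydrogen on the lead-poisoned palladium surface (Lindlar semi-hydrogenation) gives the (Z)-alkene and stops there, quinoline suppressing over-reduction.

Step 7
Reactants: 12 methyl (5Z)-7-hydroxyhept-5-enoate
Product: 13 methyl (5Z)-7-oxohept-5-enoate
Conditions: MnO2, CH2Cl2, 0 °C; filtered, concentrated cold and used at once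
Reagents that add atoms: none
Why: Selective allylic alcohol oxidation on the MnO2 surface under neutral conditions should give the enal with the (Z)-geometry kept, provided the sensitive aldehyde is not stored.

Step 8
Reactants: 8 (4S)-4-acetoxy-2-chloro-4-[(2Z)-oct-2-en-1-yl]cyclopent-2-en-1-one; 13 methyl (5Z)-7-oxohept-5-enoate
Product: 14 methyl (5Z)-7-[(2S)-2-acetoxy-4-chloro-2-[(2Z)-oct-2-en-1-yl]-5-oxocyclopent-3-en-1-yl]-7-hydroxyhept-5-enoate (mixture of diastereomers at the carbinol carbon and ring C-5)
Conditions: Bu2BOTf, i-Pr2NEt, CH2Cl2, −78 °C; then 13, −78 to −40 °C; pH 7 buffer, MeOH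
Reagents that add atoms: none
Why: Boron-mediated aldol addition, in which soft enolisation can only occur at ring C-5 and keeps the enol oxygen covalently bound to boron so that the neighbouring tertiary acetate should be neither expelled nor attacked, and in which 1,2-addition to the enal at low temperature keeps the (5Z)-geometry; the two new stereocentres form as a mixture and are both removed in step 9.

Step 9
Reactants: 14 methyl (5Z)-7-[(2S)-2-acetoxy-4-chloro-2-[(2Z)-oct-2-en-1-yl]-5-oxocyclopent-3-en-1-yl]-7-hydroxyhept-5-enoate
Product: 16 methyl (5Z)-7-[(1E,2R)-2-acetoxy-4-chloro-2-[(2Z)-oct-2-en-1-yl]-5-oxocyclopent-3-en-1-ylidene]hept-5-enoate, via allylic acetate 15 (not isolated)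
Conditions: Ac2O, DMAP, Et3N, CH2Cl2, 0 °C; then DBU, 0 °C to rt
Reagents that add atoms: none
Why: Acetylation of the secondary aldol hydroxyl and E1cB elimination of acetate (aldol condensation by dehydration) should give the cross-conjugated dienone, mainly as the (E)-alkylidene isomer with the chain anti to the ring carbonyl, any (Z)-alkylidene isomer being removed by chromatography, while the tertiary acetate stays because its loss would create a cyclopentadienone.

Compound list
1 | (4Z)-dec-4-enal | CCCCC/C=C\CCC=O | starting material
2 | rac-(4Z)-2-acetoxydec-4-enal | CCCCC/C=C\CC(OC(C)=O)C=O | intermediate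
3 | (2S,5S)-2,5-dimethylpyrrolidine | C[C@H]1CC[C@H](C)N1 | starting material
4 | (1Z,4Z)-1-[(2S,5S)-2,5-dimethylpyrrolidin-1-yl]deca-1,4-dien-2-yl acetate | CCCCC/C=C\C/C(OC(C)=O)=C/N1[C@@H](C)CC[C@@H]1C | intermediate
5 | 1,3-dichloroacetone | ClCC(=O)CCl | starting material
6 | (2S,5S)-1-[(2S,4Z)-2-acetoxy-2-(3-chloro-2-oxopropyl)dec-4-en-1-ylidene]-2,5-dimethylpyrrolidin-1-ium chloride | CCCCC/C=C\C[C@](OC(C)=O)(CC(=O)CCl)C=[N+]1[C@@H](C)CC[C@@H]1C.[Cl-] | intermediate
7 | (4S)-4-acetoxy-2-chloro-3-[(2S,5S)-2,5-dimethylpyrrolidin-1-yl]-4-[(2Z)-oct-2-en-1-yl]cyclopentan-1-one hydrochloride (mixture at C-2 and C-3) | CCCCC/C=C\C[C@@]1(OC(C)=O)C(N2[C@@H](C)CC[C@@H]2C)C(Cl)C(=O)C1.Cl | intermediate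
8 | (4S)-4-acetoxy-2-chloro-4-[(2Z)-oct-2-en-1-yl]cyclopent-2-en-1-one | CCCCC/C=C\C[C@@]1(OC(C)=O)C=C(Cl)C(=O)C1 | intermediate
9 | hex-5-ynoic acid | C#CCCCC(=O)O | starting material
10 | 7-hydroxyhept-5-ynoic acid | OCC#CCCCC(=O)O | intermediate
11 | methyl 7-hydroxyhept-5-ynoate | OCC#CCCCC(=O)OC | intermediate
12 | methyl (5Z)-7-hydroxyhept-5-enoate | OC/C=C\CCCC(=O)OC | intermediate
13 | methyl (5Z)-7-oxohept-5-enoate | O=C/C=C\CCCC(=O)OC | intermediate
14 | methyl (5Z)-7-[(2S)-2-acetoxy-4-chloro-2-[(2Z)-oct-2-en-1-yl]-5-oxocyclopent-3-en-1-yl]-7-hydroxyhept-5-enoate | CCCCC/C=C\C[C@@]1(OC(C)=O)C=C(Cl)C(=O)C1C(O)/C=C\CCCC(=O)OC | intermediate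
15 | methyl (5Z)-7-acetoxy-7-[(2S)-2-acetoxy-4-chloro-2-[(2Z)-oct-2-en-1-yl]-5-oxocyclopent-3-en-1-yl]hept-5-enoate | CCCCC/C=C\C[C@@]1(OC(C)=O)C=C(Cl)C(=O)C1C(OC(C)=O)/C=C\CCCC(=O)OC | intermediate
16 | methyl (5Z)-7-[(1E,2R)-2-acetoxy-4-chloro-2-[(2Z)-oct-2-en-1-yl]-5-oxocyclopent-3-en-1-ylidene]hept-5-enoate | CCCCC/C=C\C[C@@]1(OC(C)=O)C=C(Cl)C(=O)/C1=C/C=C\CCCC(=O)OC | target

Total step count: 9. Longest linear sequence: 6 steps (steps 4 to 9).

Steps most likely to fail

Step 3 (key step). The enamine may not adopt a single geometry, or the alkylation may not distinguish its two faces well, so that the quaternary centre forms with low enantiomeric purity; N-alkylation and loss of acetate from the open-chain iminium are further ways out. Fallback: stereocontrol is given up in the annulation and regained by separation. Setting out from 2, condensation with pyrrolidine (4 Å molecular sieves, CH2Cl2) would give the achiral enamine (4Z)-1-(pyrrolidin-1-yl)deca-1,4-dien-2-yl acetate F1. With 5 under the conditions of step 3 this should give racemic 4-acetoxy-2-chloro-4-[(2Z)-oct-2-en-1-yl]cyclopent-2-en-1-one F2. Preparative chromatography on a cellulose tris(3,5-dimethylphenylcarbamate) phase then comes back to the route at 8.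

Step 8. Enolisation next to the tertiary acetate may lead to its loss by β-elimination toward a cyclopentadienone or to acyl migration, and the amine base may isomerise the (Z)-enal. Fallback: no base is present when the aldehyde reacts. Setting out from 8, TMSOTf and Et3N (CH2Cl2, 0 °C) would give the silyl dienol ether (1S)-3-chloro-1-[(2Z)-oct-2-en-1-yl]-4-[(trimethylsilyl)oxy]cyclopenta-2,4-dien-1-yl acetate F3, freed from amine salts by filtration through a short pad. Its Mukaiyama aldol addition to 13 (BF3·OEt2, CH2Cl2, −78 °C) comes back to the route at 14.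

Step 1. The O-acetyl member of this reagent family is less documented than the O-benzoyl one, so the sigmatropic transfer may be sluggish, and a second acyloxylation or self-condensation of the aldehyde may compete. Fallback: oxidation of a preformed enol ether. Setting out from 1, TMSCl, Et3N and NaI in MeCN would give the silyl enol ether (4Z)-1-[(trimethylsilyl)oxy]deca-1,4-diene F4 (mixture of 1E and 1Z). Its oxidation with Pb(OAc)4 (CH2Cl2, −20 °C, the Pb(OAc)4 variant of the Rubottom oxidation) comes back to the route at 2.

Further compounds
F1 | step 3 | (4Z)-1-(pyrrolidin-1-yl)deca-1,4-dien-2-yl acetate | CCCCC/C=C\CC(OC(C)=O)=CN1CCCC1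
F2 | step 3 | racemic 4-acetoxy-2-chloro-4-[(2Z)-oct-2-en-1-yl]cyclopent-2-en-1-one | CCCCC/C=C\CC1(OC(C)=O)C=C(Cl)C(=O)C1
F3 | step 8 | (1S)-3-chloro-1-[(2Z)-oct-2-en-1-yl]-4-[(trimethylsilyl)oxy]cyclopenta-2,4-dien-1-yl acetate | CCCCC/C=C\C[C@@]1(OC(C)=O)C=C(Cl)C(O[Si](C)(C)C)=C1
F4 | step 1 | (4Z)-1-[(trimethylsilyl)oxy]deca-1,4-diene | CCCCC/C=C\CC=CO[Si](C)(C)C
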